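**Retrosynthetic overview**
- Target ⇒ fourfold O-demethylation of its tetramethyl ether ⇒ hydrogenation of the corresponding E-stilbene (CH=CH → CH2CH2).
- The E-stilbene ⇒ one-flask, three-component assembly on a bought 3,5-dimethoxyphenyl iodide: two ortho aryl–CH2 bonds (from 4-methoxybenzyl chloride) and the ipso aryl–vinyl bond (from styrene), by a palladium/norbornene ortho,ortho′-dibenzylation/ipso-Heck reaction (the proposed new step).
- No ring is formed: the central ring A, the two phenol rings B and the phenyl ring C are all bought; they are attached in the order B, B, C in a single operation.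

Assumption: the target has no stereocentre or other stereogenic element (it is achiral), so no enantiocontrol is needed; the only stereo-element on the route, the E-alkene of compound 4, is erased in step 2.

**Step 1**
Reactants: 1 1-iodo-3,5-dimethoxybenzene; 2 4-methoxybenzyl chloride (3 equiv); 3 styrene (2 equiv)
Product: 4 (E)-1,5-dimethoxy-2,4-bis(4-methoxybenzyl)-3-(2-phenylethenyl)benzene
Conditions: Pd(OAc)2 (10 mol%), tri(2-furyl)phosphine (20 mol%), norbornene (2 equiv), Cs2CO3 (4 equiv), MeCN, 90 °C, 24 h
Reagents that add atoms: none
Why: Proposed new method: a Catellani-type palladium/norbornene three-component reaction applied to an aryl iodide whose two ortho C–H bonds are each flanked by a meta-methoxy group, with a benzylic chloride as the alkylating partner. Zerovalent palladium inserts into the carbon–iodine bond of 1 and norbornene carbopalladation gives a catalyst-bound alkylpalladium with no accessible syn β-hydrogen, which therefore palladates the neighbouring ortho C–H by carbonate-assisted concerted metalation–deprotonation (the small methoxy group acidifies this C–H inductively and can turn its methyl away from the metal). The resulting divalent palladacycle is oxidised by SN2-type attack on 2 to tetravalent palladium, and aryl–benzyl reductive elimination installs the first benzyl; the sequence repeats at the second ortho site. The two ortho benzyls, buttressed by the methoxy groups, then force β-carbon elimination of norbornene, and the 2,6-disubstituted arylpalladium is trapped by a Heck reaction with 3 (syn insertion, syn β-hydride elimination) to give the E-alkene. The closest known reaction type is the Catellani ortho,ortho′-dialkylation/ipso-Heck of aryl iodides without meta substituents using primary alkyl halides.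

**Step 2**
Reactants: 4 (E)-1,5-dimethoxy-2,4-bis(4-methoxybenzyl)-3-(2-phenylethenyl)benzene
Product: 5 1,5-dimethoxy-2,4-bis(4-methoxybenzyl)-3-(2-phenylethyl)benzene
Conditions: H2 (1 atm), 10% Pd/C, EtOAc–EtOH, rt
Reagents that add atoms: none
Why: Heterogeneous catalytic hydrogenation of a 1,2-disubstituted styrenyl alkene; aryl methyl ethers and diarylmethane C–C bonds are inert to H2 over Pd/C, and no stereocentre is created.

**Step 3**
Reactants: 5 1,5-dimethoxy-2,4-bis(4-methoxybenzyl)-3-(2-phenylethyl)benzene
Product: 7 4,6-bis(4-hydroxybenzyl)-5-(2-phenylethyl)benzene-1,3-diol, via tetrakis(dibromoboryl) ether 6 (not isolated)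
Conditions: BBr3 (8 equiv), CH2Cl2, −78 °C to rt, 12 h; then H2O, 0 °C
Reagents that add atoms: none
Why: BBr3 cleavage of aryl methyl ethers (Lewis acid-mediated O-demethylation): boron coordinates each ether oxygen, bromide attacks the methyl group by SN2, and the aryl borate is hydrolysed on work-up; the molecule holds only arenes and sp3 C–H bonds besides the four ethers.

**Compound list**
1 | 1-iodo-3,5-dimethoxybenzene | COc1cc(I)cc(OC)c1 | starting material
2 | 4-methoxybenzyl chloride, i.e. 1-(chloromethyl)-4-methoxybenzene | COc1ccc(CCl)cc1 | starting material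
3 | styrene | C=Cc1ccccc1 | starting material
4 | (E)-1,5-dimethoxy-2,4-bis(4-methoxybenzyl)-3-(2-phenylethenyl)benzene | COc1ccc(Cc2c(OC)cc(OC)c(Cc3ccc(OC)cc3)c2/C=C/c2ccccc2)cc1 | intermediate
5 | 1,5-dimethoxy-2,4-bis(4-methoxybenzyl)-3-(2-phenylethyl)benzene | COc1ccc(Cc2c(OC)cc(OC)c(Cc3ccc(OC)cc3)c2CCc2ccccc2)cc1 | intermediate
6 | 1,5-bis(dibromoboryloxy)-2,4-bis[4-(dibromoboryloxy)benzyl]-3-(2-phenylethyl)benzene | BrB(Br)Oc1ccc(Cc2c(OB(Br)Br)cc(OB(Br)Br)c(Cc3ccc(OB(Br)Br)cc3)c2CCc2ccccc2)cc1 | intermediate
7 | 4,6-bis(4-hydroxybenzyl)-5-(2-phenylethyl)benzene-1,3-diol (CNP0361781.0) | Oc1ccc(Cc2c(O)cc(O)c(Cc3ccc(O)cc3)c2CCc2ccccc2)cc1 | target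

**Total step count:** 3. **Longest linear sequence:** 3 steps (1 → 4 → 5 → 7).

**Steps most likely to fail, with fallbacks**

Step 1 (the proposed new step, highest risk). Three failure modes are foreseeable:
- Palladation of the C–H bonds next to the methoxy groups may be too slow, giving the plain Heck product or mono-benzylated material.
- The 2-benzylarylpalladium may close onto the neighbouring anisyl ring to give a fluorene before styrene inserts.
- Chloride 2 may be consumed by direct reaction with zerovalent palladium.

The fallback uses known chemistry only; it sets out from 1 and 3 (and uses 2) and comes back to the route at 5. A Heck coupling of 1 with 3 (Pd(OAc)2, P(o-tolyl)3, K2CO3, DMF, 100 °C) gives (E)-1,3-dimethoxy-5-(2-phenylethenyl)benzene F1. Hydrogenation (H2, Pd/C, EtOAc, rt) gives 1,3-dimethoxy-5-(2-phenylethyl)benzene F2. Electrophilic dibromination with NBS (2.1 equiv, MeCN, 0 °C to rt) goes para to each methoxy group, the site between the two methoxy groups being the most hindered, and gives 2,4-dibromo-1,5-dimethoxy-3-(2-phenylethyl)benzene F3. Separately, 2 is turned with zinc dust and LiCl in THF at rt into (4-methoxybenzyl)zinc chloride F4. A twofold Negishi coupling of F3 with F4 (3 equiv; Pd(OAc)2, SPhos, THF, 60 °C) gives 5. Step 2 is then not needed and step 3 follows.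

Step 3 (global demethylation). The HBr formed can cause acid-mediated migration or loss of the electron-rich 4-hydroxybenzyl groups (retro-Friedel–Crafts), and the cleavage may stop at partly methylated material. The fallback changes the protecting-group plan so that the harsh demethylation is done on the simple aryl iodide and the last step is a neutral hydrogenolysis. It sets out from 1 (and uses 3), comes back to the route at 7, and reuses the step 1 method, which will have been validated by the time step 3 is reached. Treatment of 1 with BBr3 (CH2Cl2, −78 °C to rt; then H2O) gives, by way of 1,3-bis(dibromoboryloxy)-5-iodobenzene F5 formed in the flask, 5-iodobenzene-1,3-diol F6. O-Benzylation (benzyl bromide, K2CO3, DMF, rt) gives 1,3-bis(benzyloxy)-5-iodobenzene F7. The step 1 conditions, with commercially available 4-(benzyloxy)benzyl chloride F8 in place of 2 and with 3, give (E)-1,5-bis(benzyloxy)-2,4-bis[4-(benzyloxy)benzyl]-3-(2-phenylethenyl)benzene F9. One operation with H2 (1–3 atm) over Pd/C in EtOAc–MeOH then saturates the alkene and cleaves all four benzyl ethers to give 7.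

Step 2 (hydrogenation, lowest risk). The alkene sits between two ortho benzyl groups and may adsorb poorly on the metal surface, and traces of iodide or phosphine carried over from step 1 may poison Pd/C. The fallback replaces surface-catalysed hydrogenation by a stoichiometric, metal-free diimide reduction, which is a concerted syn transfer of two hydrogens from HN=NH that needs no catalyst surface. It sets out from 4 and comes back to the route at 5: p-toluenesulfonyl hydrazide (5 equiv), NaOAc (5 equiv), THF–H2O, reflux. New compounds on this way: none F0.

**Further compounds**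
F1 | step 1 | (E)-1,3-dimethoxy-5-(2-phenylethenyl)benzene | COc1cc(/C=C/c2ccccc2)cc(OC)c1
F2 | step 1 | 1,3-dimethoxy-5-(2-phenylethyl)benzene | COc1cc(CCc2ccccc2)cc(OC)c1
F3 | step 1 | 2,4-dibromo-1,5-dimethoxy-3-(2-phenylethyl)benzene | COc1cc(OC)c(Br)c(CCc2ccccc2)c1Br
F4 | step 1 | (4-methoxybenzyl)zinc chloride | COc1ccc(C[Zn]Cl)cc1
F0 | step 2 | none | none
F5 | step 3 | 1,3-bis(dibromoboryloxy)-5-iodobenzene | BrB(Br)Oc1cc(I)cc(OB(Br)Br)c1
F6 | step 3 | 5-iodobenzene-1,3-diol | Oc1cc(O)cc(I)c1
F7 | step 3 | 1,3-bis(benzyloxy)-5-iodobenzene | Ic1cc(OCc2ccccc2)cc(OCc2ccccc2)c1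
F8 | step 3 | 4-(benzyloxy)benzyl chloride | ClCc1ccc(OCc2ccccc2)cc1
F9 | step 3 | (E)-1,5-bis(benzyloxy)-2,4-bis[4-(benzyloxy)benzyl]-3-(2-phenylethenyl)benzene | c1ccccc1COc1ccc(Cc2c(OCc3ccccc3)cc(OCc3ccccc3)c(Cc3ccc(OCc4ccccc4)cc3)c2/C=C/c2ccccc2)cc1
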